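## Structural features

The target is a 2,4-diformylphloroglucinol whose remaining ring carbon carries a benzylic methine C1' (with an isobutyl chain, C2' and C3') bonded to the quaternary carbon C7 of a bicyclic sesquiterpenoid carbinol; the core locants used throughout are C1 (CH–CH3), C2, C3, C4 (CH–C(CH3)2OH), C4a, C5, C6, C7, C8 (=CH) and C8a, with ring A = C4a–C5–C6–C7–C8–C8a and ring B = C8a–C1–C2–C3–C4–C4a. Ring A holds the only C=C bond, C8=C8a, which is trisubstituted, exocyclic to ring B and flanked by the quaternary C7. There are five stereocenters: C1' (S) and C7 (S) are adjacent, C7 is 1,4 to C4a (R) across ring A, C4a is adjacent to C4 (S), and C1 (R) is cis-1,4 to C4 on ring B, so its methyl group is axial when the bulky C4 group is equatorial. Fragile groups are the two aldehydes and three acidic phenols (chelating, able to add to the alkene under acid), the tertiary alcohol (dehydration) and the alkene itself, which acid or metal hydrides could move into a tetrasubstituted position. The real difficulty is the C7/C1' pair: a fully substituted carbon whose three ring-side substituents (CH3, C6H2, C8H=) differ little in size, joined to a stereogenic benzylic carbon bearing a 2,6-disubstituted arene, so that intermolecular union of the two halves has no reliable facial bias. A smaller problem is that the C1 methyl group sits in the epimer that neither enolate protonation nor equilibration of a ring B ketone favours. The key step exploits the fact that C7 is the allylic carbon of C8=C8a: the array C1'–C7–C8=C8a is the product pattern of a [3,3] shift from an ester oxygen on C8a, so the bond, both stereocenters and the alkene position can be set together.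

## Logic of the disconnections

24 to 23: the three aryl O–CH3 bonds are added back. The free diformylphloroglucinol is acidic, chelating and able to cyclize onto the alkene, so it is unveiled last. The forward step must cleave three methyl ethers without acid; each is ortho or para to a formyl group, which allows nucleophilic demethylation.

23 to 21 to 20: the two aryl–CHO bonds are cut (through the aryl bromides). A formyl-free, electron-rich arene is needed for the enolate chemistry of the key step and survives hydride and radical steps. The forward formylation must avoid Lewis acids because of the tertiary alcohol and alkene, hence halogen–lithium exchange.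

20 to 19: the C–OH bond of the tertiary alcohol is cut back to the isopropenyl group of the chiral-pool terpene. This removes any need for a protecting group on a second tertiary alcohol. The forward hydration must be Markovnikov and select the 1,1-disubstituted alkene over the hindered ring alkene.

19 to 16 (through 18 and 17): the C2'–C3' bond is cut and oxygen is placed on C2'. The isobutyl chain is grown from the carbonyl carbon that the key step delivers. The forward steps must add an isopropyl group to a hindered, epimerizable α-aryl aldehyde and remove the oxygen under neutral conditions.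

16 to 15 to 14: oxidation-level changes only, from the carboxylic acid that the key step gives.

14 to 10 (key disconnection): the C7–C1' bond is cut, the C8a–O bond is restored and the alkene returns to C7=C8. In one sentence, the route is an Ireland–Claisen rearrangement of the arylacetate of a ring-fusion tertiary allylic alcohol, 10. This ties C7 to an existing carbinol center by a suprafacial shift, ties C1' to C7 through a cyclic transition state, and fixes the alkene position. The gain is the step from a vicinal quaternary/tertiary pair to a simple ester. The demands are one enolate geometry, one transition-state topology and no ionization of the tertiary allylic ester.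

10 to 7 and 8: the acyl C–O bond is cut. 8 is commercial; the forward step must acylate a hindered tertiary alcohol.

7 to 6: the C7=C8 bond is cut (ring-closing metathesis). The bicyclic alcohol becomes a monocyclic triene; the forward step must form a trisubstituted ring alkene and leave the isopropenyl group alone.

6 to 5: the C8a–C8 bond is cut (vinyl addition to the ring B ketone). The forward step must deliver the vinyl group to the β face so that the oxygen is cis to H-4a.

5 to 2 and 3: the C4a–C5 bond is cut (enolate alkylation). The forward step must deprotonate only the CH2 side of the ketone, alkylate trans to the isopropenyl group and not epimerize C1.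

2 to 1: the C1–H and C2–H bonds are removed, back to (S)-carvone, which supplies C4. The forward reduction must give the cis (axial-methyl) ketone, which requires catalyst control.

## Other disconnections considered

Alternative 1: the first that comes to mind. Cut C7–C1' in the polar sense. The forward key step is ionization of the benzylic carbinol A1 with a Lewis acid and capture of the cation at the α-carbon (C7) of silyl dienol ether A2, giving the C6 ketone A3.
- The cation is planar and C7 of A2 is flanked by groups of similar size, so nothing in either partner fixes C1'; control would need an external chiral element on the cation.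
- The face of C7 is chosen only by the remote ring B.
- A3 still carries a neopentyl ketone that must be removed next to the new quaternary carbon, and A2 needs its own enone synthesis.
- The chosen plan sets both centers in one intramolecular event and needs no extra oxygen in ring A.

Alternative 2: cut C1–C8a and C4–C4a (ring B). The forward key step is a Diels–Alder reaction of the (E,E)-diene A4 with the ring A enone A5, which would give the cis-1,4 relationship of C1 and C4 directly.
- The endo adduct A6 has H-4 and H-4a cis, the C4a epimer of what is needed, and C4a is not epimerizable after the ketone is used.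
- The diene termini are both alkyl-substituted, so regiocontrol is weak.
- The face of A5 is chosen by a quaternary center two atoms away.
- A5 already contains the unsolved C7/C1' pair, so the hard problem is only moved.

Alternative 3: cut C1'–aryl and C1'–C2', building C1' from a formyl carbon on C7. The forward sequence is addition of 2,4,6-trimethoxyphenyllithium to aldehyde A7 to give carbinol A8, then ionization and capture by methallyltrimethylsilane to give A9, then hydrogenation.
- The stereo-determining event is attack on an sp2 benzylic cation next to C7, whose CH3, CH2 and CH= substituents offer no basis for selection.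
- The cation sits beside a quaternary carbon (1,2-shift) in a molecule with two acid-sensitive alkenes.
- The new alkene would have to be hydrogenated in the presence of the others.
- The chosen plan replaces this acyclic induction by a cyclic transition state.

Key step: step 6

Remark on the chemistry: the ene-reductase is assumed to protonate C2 of (S)-carvone on the same face as for (R)-carvone, which corresponds to the 2R,5S (cis) ketone 2; compounds 3 and 8 are taken as commercial.

## Steps

Step 1
Reactants: 1 (S)-(+)-carvone, (5S)-2-methyl-5-(prop-1-en-2-yl)cyclohex-2-en-1-one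
Product: 2 (2R,5S)-2-methyl-5-(prop-1-en-2-yl)cyclohexan-1-one (cis-dihydrocarvone)
Conditions: ene-reductase (old-yellow-enzyme family), NADP+ (cat.), D-glucose, glucose dehydrogenase, phosphate buffer pH 7, 30 °C
Reagents that add atoms: none
Why: Enzymatic conjugate reduction; hydride goes to C3 and the proton to C2 on opposite faces of the bound enone, so C2 (R) is set by the catalyst independently of C5, giving the cis isomer that chemical enolate protonation would not favour. Neutral pH and prompt isolation should keep the axial-methyl ketone from epimerizing.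

Step 2
Reactants: 2 (2R,5S)-2-methyl-5-(prop-1-en-2-yl)cyclohexan-1-one; 3 4-iodo-2-methylbut-1-ene
Product: 5 (2R,5S,6R)-2-methyl-6-(3-methylbut-3-en-1-yl)-5-(prop-1-en-2-yl)cyclohexan-1-one, via lithium enolate 4 (not isolated)
Conditions: LiN(i-Pr)2, THF, −78 °C; then 3, DMPU, −78 → −20 °C
Reagents that add atoms: none
Why: Kinetic ketone enolate alkylation; LiN(i-Pr)2 removes a proton from the CH2 side (C6) and leaves the CH(CH3) center untouched. The electrophile should enter anti to the adjacent isopropenyl group, giving the trans-5,6 product (future C4/C4a).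

Step 3
Reactants: 5 (2R,5S,6R)-2-methyl-6-(3-methylbut-3-en-1-yl)-5-(prop-1-en-2-yl)cyclohexan-1-one
Product: 6 (1R,2R,5S,6R)-1-ethenyl-2-methyl-6-(3-methylbut-3-en-1-yl)-5-(prop-1-en-2-yl)cyclohexan-1-ol
Conditions: CH2=CHMgBr, CeCl3, THF, −78 → 0 °C
Reagents that add atoms: vinylmagnesium bromide, C=C[Mg]Br
Why: Carbonyl addition of CH2=CHCeCl2, which is not basic enough to epimerize C2 or C6. In the chair that keeps the two large vicinal groups equatorial the C2 methyl is axial and shields the α face, so the vinyl group should enter axially from the β face; in the flipped chair α attack would be 1,3-diaxial to the isopropenyl group. The hydroxyl therefore ends α, cis to H-6 (the future H-4a), which is the cis ring fusion needed in step 6.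

Step 4
Reactants: 6 (1R,2R,5S,6R)-1-ethenyl-2-methyl-6-(3-methylbut-3-en-1-yl)-5-(prop-1-en-2-yl)cyclohexan-1-ol
Product: 7 (1R,4S,4aR,8aR)-1,7-dimethyl-4-(prop-1-en-2-yl)-2,3,4,4a,5,6-hexahydronaphthalen-8a(1H)-ol
Conditions: second-generation Grubbs catalyst (H2IMes)(PCy3)Cl2Ru=CHPh (5 mol %), CH2Cl2, 40 °C
Reagents that add atoms: none
Why: Ring-closing metathesis of the vinyl group with the 1,1-disubstituted alkene of the side chain closes ring A as a trisubstituted cyclohexene. The isopropenyl group is trans to the vinyl group and cannot close a ring with it, and closure onto the chain alkene would need a tetrasubstituted alkene.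

Step 5
Reactants: 7 (1R,4S,4aR,8aR)-1,7-dimethyl-4-(prop-1-en-2-yl)-2,3,4,4a,5,6-hexahydronaphthalen-8a(1H)-ol; 8 (2,4,6-trimethoxyphenyl)acetic acid
Product: 10 (1R,4S,4aR,8aR)-1,7-dimethyl-4-(prop-1-en-2-yl)-2,3,4,4a,5,6-hexahydronaphthalen-8a(1H)-yl (2,4,6-trimethoxyphenyl)acetate, via acid chloride 9 (not isolated)
Conditions: 8, (COCl)2, DMF (cat.), CH2Cl2, 0 °C → rt, evaporate; 7, KN(SiMe3)2, THF, −78 °C, then 9, −78 → 0 °C
Reagents that add atoms: none
Why: O-Acylation of the deprotonated hindered tertiary alcohol by the acid chloride; any aryl ketene formed from 9 under the basic conditions adds the alkoxide to give the same ester. No stereocenter is touched.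

Step 6
Reactants: 10 (1R,4S,4aR,8aR)-1,7-dimethyl-4-(prop-1-en-2-yl)-2,3,4,4a,5,6-hexahydronaphthalen-8a(1H)-yl (2,4,6-trimethoxyphenyl)acetate
Product: 14 (2S)-2-[(1R,4S,4aR,7S)-1,7-dimethyl-4-(prop-1-en-2-yl)-1,2,3,4,4a,5,6,7-octahydronaphthalen-7-yl]-2-(2,4,6-trimethoxyphenyl)acetic acid, via potassium enolate 11 (not isolated), via silyl ketene acetal 12 (not isolated), via trimethylsilyl ester 13 (not isolated)
Conditions: KN(SiMe3)2, THF–DMPU, −78 °C; Me3SiCl; −78 °C → rt; 1 M HCl
Reagents that add atoms: none
Why: Ireland–Claisen rearrangement: deprotonation of 10 should give enolate 11 with the aryl group cis to O–K (Z), the geometry that keeps the 2,6-disubstituted arene away from the bulky tertiary alkoxy group and lets an ortho methoxy group bind potassium; silylation fixes it as 12, which undergoes a concerted suprafacial [3,3] shift on warming, and hydrolysis of 13 gives 14. The closest known reaction type is the ester enolate Claisen rearrangement of cyclohex-2-enyl and tertiary allylic esters, which builds a quaternary carbon next to a tertiary one. No ring is closed: the C8a–O bond breaks, the C7–C1' bond forms and the ring A double bond moves from C7=C8 to C8=C8a. C7 is controlled by the C8a carbinol set in step 3, because the new bond forms on the α face that carried the oxygen; in the cis-fused system this C–O bond is axial to ring A and aligned with the π bond. C1' is controlled by the Z ketene acetal geometry together with a boat-like transition state, in which the aryl group lies under the C7 methyl group and H-1' under C6; the chair would place the C(OSiMe3) carbon and its silyloxy group under ring A, which is why cyclohexenyl esters generally rearrange through the boat. The step needs Z over E geometry, boat over chair and [3,3] shift over ionization of the tertiary allylic ester; these are secured by the substitution pattern and dissociating solvent, by the ring, and by running the shift at or below room temperature.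

Step 7
Reactants: 14 (2S)-2-[(1R,4S,4aR,7S)-1,7-dimethyl-4-(prop-1-en-2-yl)-1,2,3,4,4a,5,6,7-octahydronaphthalen-7-yl]-2-(2,4,6-trimethoxyphenyl)acetic acid
Product: 15 (2S)-2-[(1R,4S,4aR,7S)-1,7-dimethyl-4-(prop-1-en-2-yl)-1,2,3,4,4a,5,6,7-octahydronaphthalen-7-yl]-2-(2,4,6-trimethoxyphenyl)ethan-1-ol
Conditions: LiAlH4, THF, 0 °C → reflux
Reagents that add atoms: none
Why: Hydride reduction of the carboxylic acid to the primary alcohol; the carboxylate is not enolized by the hydride, so C1' is kept.

Step 8
Reactants: 15 (2S)-2-[(1R,4S,4aR,7S)-1,7-dimethyl-4-(prop-1-en-2-yl)-1,2,3,4,4a,5,6,7-octahydronaphthalen-7-yl]-2-(2,4,6-trimethoxyphenyl)ethan-1-ol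
Product: 16 (2S)-2-[(1R,4S,4aR,7S)-1,7-dimethyl-4-(prop-1-en-2-yl)-1,2,3,4,4a,5,6,7-octahydronaphthalen-7-yl]-2-(2,4,6-trimethoxyphenyl)acetaldehyde
Conditions: Dess–Martin periodinane, NaHCO3, CH2Cl2, 0 °C → rt
Reagents that add atoms: none
Why: Dess–Martin oxidation under buffered conditions, chosen so that the hindered α-aryl aldehyde is not epimerized at C1'.

Step 9
Reactants: 16 (2S)-2-[(1R,4S,4aR,7S)-1,7-dimethyl-4-(prop-1-en-2-yl)-1,2,3,4,4a,5,6,7-octahydronaphthalen-7-yl]-2-(2,4,6-trimethoxyphenyl)acetaldehyde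
Product: 17 (1S)-1-[(1R,4S,4aR,7S)-1,7-dimethyl-4-(prop-1-en-2-yl)-1,2,3,4,4a,5,6,7-octahydronaphthalen-7-yl]-3-methyl-1-(2,4,6-trimethoxyphenyl)butan-2-ol (both C2 epimers)
Conditions: i-PrMgCl, CeCl3, THF, −78 °C
Reagents that add atoms: isopropylmagnesium chloride, CC(C)[Mg]Cl
Why: Carbonyl addition of i-PrCeCl2; the Grignard reagent alone would reduce or enolize this hindered aldehyde. The new carbinol center is removed in step 11, so its configuration does not matter.

Step 10
Reactants: 17 (1S)-1-[(1R,4S,4aR,7S)-1,7-dimethyl-4-(prop-1-en-2-yl)-1,2,3,4,4a,5,6,7-octahydronaphthalen-7-yl]-3-methyl-1-(2,4,6-trimethoxyphenyl)butan-2-ol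
Product: 18 O-[(1S)-1-[(1R,4S,4aR,7S)-1,7-dimethyl-4-(prop-1-en-2-yl)-1,2,3,4,4a,5,6,7-octahydronaphthalen-7-yl]-3-methyl-1-(2,4,6-trimethoxyphenyl)butan-2-yl] S-methyl carbonodithioate
Conditions: NaH, CS2, THF, 0 °C → rt; then CH3I
Reagents that add atoms: carbon disulfide, S=C=S; iodomethane, CI
Why: Xanthate formation from the secondary alcohol, the standard activation for radical deoxygenation; it works on hindered alcohols.

Step 11
Reactants: 18 O-[(1S)-1-[(1R,4S,4aR,7S)-1,7-dimethyl-4-(prop-1-en-2-yl)-1,2,3,4,4a,5,6,7-octahydronaphthalen-7-yl]-3-methyl-1-(2,4,6-trimethoxyphenyl)butan-2-yl] S-methyl carbonodithioate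
Product: 19 (1R,4S,4aR,7S)-1,7-dimethyl-7-[(1S)-3-methyl-1-(2,4,6-trimethoxyphenyl)butyl]-4-(prop-1-en-2-yl)-1,2,3,4,4a,5,6,7-octahydronaphthalene
Conditions: Bu3SnH, AIBN (cat.), toluene, 100 °C
Reagents that add atoms: none
Why: Barton–McCombie deoxygenation; the secondary C2' radical should be reduced by Bu3SnH faster than it can undergo 1,2-aryl shift or 5-endo cyclization. Neutral radical conditions leave C1' and both alkenes untouched.

Step 12
Reactants: 19 (1R,4S,4aR,7S)-1,7-dimethyl-7-[(1S)-3-methyl-1-(2,4,6-trimethoxyphenyl)butyl]-4-(prop-1-en-2-yl)-1,2,3,4,4a,5,6,7-octahydronaphthalene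
Product: 20 2-[(1R,4S,4aR,7S)-1,7-dimethyl-7-[(1S)-3-methyl-1-(2,4,6-trimethoxyphenyl)butyl]-1,2,3,4,4a,5,6,7-octahydronaphthalen-4-yl]propan-2-ol
Conditions: Co(acac)2 (cat.), PhSiH3, O2 (1 atm), THF, rt
Reagents that add atoms: dioxygen, O=O
Why: Mukaiyama hydration; hydrogen-atom transfer from a cobalt hydride to the accessible 1,1-disubstituted alkene gives the tertiary radical, which is trapped by O2 (Markovnikov). The ring alkene between the quaternary C7 and the ring fusion should react much more slowly, and the arene is inert.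

Step 13
Reactants: 20 2-[(1R,4S,4aR,7S)-1,7-dimethyl-7-[(1S)-3-methyl-1-(2,4,6-trimethoxyphenyl)butyl]-1,2,3,4,4a,5,6,7-octahydronaphthalen-4-yl]propan-2-ol
Product: 21 2-[(1R,4S,4aR,7S)-7-[(1S)-1-(3,5-dibromo-2,4,6-trimethoxyphenyl)-3-methylbutyl]-1,7-dimethyl-1,2,3,4,4a,5,6,7-octahydronaphthalen-4-yl]propan-2-ol
Conditions: NBS (2.05 equiv), CH3CN, 0 °C
Reagents that add atoms: N-bromosuccinimide, O=C1CCC(=O)N1Br
Why: Electrophilic aromatic bromination of the two free positions of the trimethoxyarene, which are far more nucleophilic than the hindered alkene.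

Step 14
Reactants: 21 2-[(1R,4S,4aR,7S)-7-[(1S)-1-(3,5-dibromo-2,4,6-trimethoxyphenyl)-3-methylbutyl]-1,7-dimethyl-1,2,3,4,4a,5,6,7-octahydronaphthalen-4-yl]propan-2-ol
Product: 23 5-[(1S)-1-[(1R,4S,4aR,7S)-4-(2-hydroxypropan-2-yl)-1,7-dimethyl-1,2,3,4,4a,5,6,7-octahydronaphthalen-7-yl]-3-methylbutyl]-2,4,6-trimethoxybenzene-1,3-dicarbaldehyde, via lithiated arene 22 (not isolated)
Conditions: t-BuLi (5.5 equiv), THF, −78 °C; DMF, −78 → 0 °C; aq. NH4Cl
Reagents that add atoms: N,N-dimethylformamide, CN(C)C=O
Why: Double bromine–lithium exchange, each aryllithium being flanked and stabilized by two methoxy groups, then formylation with DMF. The alcohol is carried as its lithium alkoxide, and no Lewis acid touches the tertiary alcohol or alkene.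

Step 15
Reactants: 23 5-[(1S)-1-[(1R,4S,4aR,7S)-4-(2-hydroxypropan-2-yl)-1,7-dimethyl-1,2,3,4,4a,5,6,7-octahydronaphthalen-7-yl]-3-methylbutyl]-2,4,6-trimethoxybenzene-1,3-dicarbaldehyde
Product: 24 5-[(1S)-1-[(1R,4S,4aR,7S)-4-(2-hydroxypropan-2-yl)-1,7-dimethyl-1,2,3,4,4a,5,6,7-octahydronaphthalen-7-yl]-3-methylbutyl]-2,4,6-trihydroxybenzene-1,3-dicarbaldehyde (CNP0200991.2)
Conditions: NaSC6H4-4-CH3 (excess), HMPA–toluene, 110 °C; then 1 M HCl
Reagents that add atoms: none
Why: Nucleophilic (SN2) demethylation by thiolate; every methoxy group is ortho or para to a formyl group, which stabilizes the departing phenoxide. The basic, acid-free medium should leave the tertiary alcohol and the trisubstituted alkene alone.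

## Compound list

1 | (S)-(+)-carvone, (5S)-2-methyl-5-(prop-1-en-2-yl)cyclohex-2-en-1-one | CC1=CC[C@@H](CC1=O)C(C)=C | starting material
2 | (2R,5S)-2-methyl-5-(prop-1-en-2-yl)cyclohexan-1-one | C[C@@H]1CC[C@@H](CC1=O)C(C)=C | intermediate
3 | 4-iodo-2-methylbut-1-ene | CC(=C)CCI | starting material
4 | lithium (3S,6R)-6-methyl-3-(prop-1-en-2-yl)cyclohex-1-en-1-olate | C[C@@H]1CC[C@H](C(C)=C)C=C1O[Li] | intermediate
5 | (2R,5S,6R)-2-methyl-6-(3-methylbut-3-en-1-yl)-5-(prop-1-en-2-yl)cyclohexan-1-one | C[C@@H]1CC[C@H](C(C)=C)[C@@H](CCC(C)=C)C1=O | intermediate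
6 | (1R,2R,5S,6R)-1-ethenyl-2-methyl-6-(3-methylbut-3-en-1-yl)-5-(prop-1-en-2-yl)cyclohexan-1-ol | C[C@@H]1CC[C@H](C(C)=C)[C@@H](CCC(C)=C)[C@@]1(O)C=C | intermediate
7 | (1R,4S,4aR,8aR)-1,7-dimethyl-4-(prop-1-en-2-yl)-2,3,4,4a,5,6-hexahydronaphthalen-8a(1H)-ol | C[C@@H]1CC[C@H](C(C)=C)[C@H]2CCC(C)=C[C@@]12O | intermediate
8 | (2,4,6-trimethoxyphenyl)acetic acid | COc1cc(OC)c(CC(O)=O)c(OC)c1 | starting material
9 | (2,4,6-trimethoxyphenyl)acetyl chloride | COc1cc(OC)c(CC(Cl)=O)c(OC)c1 | intermediate
10 | (1R,4S,4aR,8aR)-1,7-dimethyl-4-(prop-1-en-2-yl)-2,3,4,4a,5,6-hexahydronaphthalen-8a(1H)-yl (2,4,6-trimethoxyphenyl)acetate | C[C@@H]1CC[C@H](C(C)=C)[C@H]2CCC(C)=C[C@@]12OC(=O)Cc1c(OC)cc(OC)cc1OC | intermediate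
11 | potassium (Z)-1-{[(1R,4S,4aR,8aR)-1,7-dimethyl-4-(prop-1-en-2-yl)-2,3,4,4a,5,6-hexahydronaphthalen-8a(1H)-yl]oxy}-2-(2,4,6-trimethoxyphenyl)ethen-1-olate | C[C@@H]1CC[C@H](C(C)=C)[C@H]2CCC(C)=C[C@@]12O/C(O[K])=C/c1c(OC)cc(OC)cc1OC | intermediate
12 | {[(Z)-1-{[(1R,4S,4aR,8aR)-1,7-dimethyl-4-(prop-1-en-2-yl)-2,3,4,4a,5,6-hexahydronaphthalen-8a(1H)-yl]oxy}-2-(2,4,6-trimethoxyphenyl)ethenyl]oxy}trimethylsilane | C[C@@H]1CC[C@H](C(C)=C)[C@H]2CCC(C)=C[C@@]12O/C(O[Si](C)(C)C)=C/c1c(OC)cc(OC)cc1OC | intermediate
13 | trimethylsilyl (2S)-2-[(1R,4S,4aR,7S)-1,7-dimethyl-4-(prop-1-en-2-yl)-1,2,3,4,4a,5,6,7-octahydronaphthalen-7-yl]-2-(2,4,6-trimethoxyphenyl)acetate | C[Si](C)(C)OC(=O)[C@H](c1c(OC)cc(OC)cc1OC)[C@]1(C)C=C2[C@H](C)CC[C@H](C(C)=C)[C@H]2CC1 | intermediate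
14 | (2S)-2-[(1R,4S,4aR,7S)-1,7-dimethyl-4-(prop-1-en-2-yl)-1,2,3,4,4a,5,6,7-octahydronaphthalen-7-yl]-2-(2,4,6-trimethoxyphenyl)acetic acid | OC(=O)[C@H](c1c(OC)cc(OC)cc1OC)[C@]1(C)C=C2[C@H](C)CC[C@H](C(C)=C)[C@H]2CC1 | intermediate
15 | (2S)-2-[(1R,4S,4aR,7S)-1,7-dimethyl-4-(prop-1-en-2-yl)-1,2,3,4,4a,5,6,7-octahydronaphthalen-7-yl]-2-(2,4,6-trimethoxyphenyl)ethan-1-ol | OC[C@H](c1c(OC)cc(OC)cc1OC)[C@]1(C)C=C2[C@H](C)CC[C@H](C(C)=C)[C@H]2CC1 | intermediate
16 | (2S)-2-[(1R,4S,4aR,7S)-1,7-dimethyl-4-(prop-1-en-2-yl)-1,2,3,4,4a,5,6,7-octahydronaphthalen-7-yl]-2-(2,4,6-trimethoxyphenyl)acetaldehyde | O=C[C@H](c1c(OC)cc(OC)cc1OC)[C@]1(C)C=C2[C@H](C)CC[C@H](C(C)=C)[C@H]2CC1 | intermediate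
17 | (1S)-1-[(1R,4S,4aR,7S)-1,7-dimethyl-4-(prop-1-en-2-yl)-1,2,3,4,4a,5,6,7-octahydronaphthalen-7-yl]-3-methyl-1-(2,4,6-trimethoxyphenyl)butan-2-ol (both C2 epimers) | CC(C)C(O)[C@H](c1c(OC)cc(OC)cc1OC)[C@]1(C)C=C2[C@H](C)CC[C@H](C(C)=C)[C@H]2CC1 | intermediate
18 | O-[(1S)-1-[(1R,4S,4aR,7S)-1,7-dimethyl-4-(prop-1-en-2-yl)-1,2,3,4,4a,5,6,7-octahydronaphthalen-7-yl]-3-methyl-1-(2,4,6-trimethoxyphenyl)butan-2-yl] S-methyl carbonodithioate | CC(C)C(OC(=S)SC)[C@H](c1c(OC)cc(OC)cc1OC)[C@]1(C)C=C2[C@H](C)CC[C@H](C(C)=C)[C@H]2CC1 | intermediate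
19 | (1R,4S,4aR,7S)-1,7-dimethyl-7-[(1S)-3-methyl-1-(2,4,6-trimethoxyphenyl)butyl]-4-(prop-1-en-2-yl)-1,2,3,4,4a,5,6,7-octahydronaphthalene | CC(C)C[C@H](c1c(OC)cc(OC)cc1OC)[C@]1(C)C=C2[C@H](C)CC[C@H](C(C)=C)[C@H]2CC1 | intermediate
20 | 2-[(1R,4S,4aR,7S)-1,7-dimethyl-7-[(1S)-3-methyl-1-(2,4,6-trimethoxyphenyl)butyl]-1,2,3,4,4a,5,6,7-octahydronaphthalen-4-yl]propan-2-ol | CC(C)C[C@H](c1c(OC)cc(OC)cc1OC)[C@]1(C)C=C2[C@H](C)CC[C@H](C(C)(C)O)[C@H]2CC1 | intermediate
21 | 2-[(1R,4S,4aR,7S)-7-[(1S)-1-(3,5-dibromo-2,4,6-trimethoxyphenyl)-3-methylbutyl]-1,7-dimethyl-1,2,3,4,4a,5,6,7-octahydronaphthalen-4-yl]propan-2-ol | CC(C)C[C@H](c1c(OC)c(Br)c(OC)c(Br)c1OC)[C@]1(C)C=C2[C@H](C)CC[C@H](C(C)(C)O)[C@H]2CC1 | intermediate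
22 | lithium 2-[(1R,4S,4aR,7S)-7-[(1S)-1-(3,5-dilithio-2,4,6-trimethoxyphenyl)-3-methylbutyl]-1,7-dimethyl-1,2,3,4,4a,5,6,7-octahydronaphthalen-4-yl]propan-2-olate | CC(C)C[C@H](c1c(OC)c([Li])c(OC)c([Li])c1OC)[C@]1(C)C=C2[C@H](C)CC[C@H](C(C)(C)O[Li])[C@H]2CC1 | intermediate
23 | 5-[(1S)-1-[(1R,4S,4aR,7S)-4-(2-hydroxypropan-2-yl)-1,7-dimethyl-1,2,3,4,4a,5,6,7-octahydronaphthalen-7-yl]-3-methylbutyl]-2,4,6-trimethoxybenzene-1,3-dicarbaldehyde | CC(C)C[C@H](c1c(OC)c(C=O)c(OC)c(C=O)c1OC)[C@]1(C)C=C2[C@H](C)CC[C@H](C(C)(C)O)[C@H]2CC1 | intermediate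
24 | 5-[(1S)-1-[(1R,4S,4aR,7S)-4-(2-hydroxypropan-2-yl)-1,7-dimethyl-1,2,3,4,4a,5,6,7-octahydronaphthalen-7-yl]-3-methylbutyl]-2,4,6-trihydroxybenzene-1,3-dicarbaldehyde (CNP0200991.2) | CC(C)C[C@H](c1c(O)c(C=O)c(O)c(C=O)c1O)[C@]1(C)C=C2[C@H](C)CC[C@H](C(C)(C)O)[C@H]2CC1 | target

## Step count and least certain steps

Total step count: 15. Longest linear sequence: 15 steps (from 1; 3 and 8 enter as commercial reagents).

Step 6 (key step).
- What may go wrong: chair-like and boat-like transition states may compete, or the enolate geometry may leak, which would erode or invert control at C1'. The tertiary allylic C–O bond may also ionize at higher temperature and scramble both new centers.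
- Fallback: an amide-acetal (Eschenmoser–Claisen) rearrangement, setting out from 7 and 9 and returning at 16. Acid chloride 9 and dimethylamine give N,N-dimethyl-2-(2,4,6-trimethoxyphenyl)acetamide F1. O-Methylation (MeOTf) and NaOMe convert it into the amide acetal 1,1-dimethoxy-N,N-dimethyl-2-(2,4,6-trimethoxyphenyl)ethan-1-amine F2. Heating 7 with F2 (xylene, 140 °C) should form, by exchange and loss of methanol, a ketene N,O-acetal whose aryl group is held cis to the allylic oxygen by allylic strain against NMe2. This is the geometry complementary to 12, and the reaction is neutral and thermal. If the ring system prefers the chair, this geometry leads to the required C1' epimer, the amide (2S)-2-[(1R,4S,4aR,7S)-1,7-dimethyl-4-(prop-1-en-2-yl)-1,2,3,4,4a,5,6,7-octahydronaphthalen-7-yl]-N,N-dimethyl-2-(2,4,6-trimethoxyphenyl)acetamide F3. F3 is reduced with Cp2Zr(H)Cl to aldehyde 16.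

Step 1.
- What may go wrong: incomplete facial control by the enzyme on this carvone enantiomer, or epimerization of the axial-methyl ketone to the more stable trans isomer during the reaction or isolation.
- Fallback: chemical reduction with equilibration and recycling, setting out from 1 and returning at 2. Conjugate reduction of 1 with LiBH(s-Bu)3 and protonation should give mainly the trans ketone (2S,5S)-2-methyl-5-(prop-1-en-2-yl)cyclohexan-1-one F4 together with 2. Compound 2 is separated by chromatography; F4 is re-equilibrated with NaOMe in MeOH and the mixture is separated again.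

Step 2.
- What may go wrong: elimination of the homoallylic iodide to isoprene, and proton transfer between product and enolate during the slow alkylation, which would scramble C2 and the regiochemistry.
- Fallback: a conjugate-addition route, setting out from 4 and returning at 5. Enolate 4 is trapped with Me3SiCl as trimethyl{[(3S,6R)-6-methyl-3-(prop-1-en-2-yl)cyclohex-1-en-1-yl]oxy}silane F5. Mukaiyama–Michael addition of F5 to methyl vinyl ketone (BF3·OEt2, CH2Cl2, −78 °C), anti to the isopropenyl group, gives the diketone (2R,5S,6R)-2-methyl-6-(3-oxobutyl)-5-(prop-1-en-2-yl)cyclohexan-1-one F6. The unhindered methyl ketone of F6 is then methylenated selectively with Ph3P=CH2 (1 equiv, THF, −78 → 0 °C) to give 5.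

Step 12.
- What may go wrong: hydrogen-atom transfer to the ring alkene as well, incomplete conversion, or peroxide by-products that resist reduction.
- Fallback: oxidative cleavage and methyl addition, setting out from 19 and returning at 20. Lemieux–Johnson cleavage of the isopropenyl group (OsO4 cat., NaIO4, 2,6-lutidine, dioxane–water), which should spare the hindered ring alkene, gives the methyl ketone 1-[(1R,4S,4aR,7S)-1,7-dimethyl-7-[(1S)-3-methyl-1-(2,4,6-trimethoxyphenyl)butyl]-1,2,3,4,4a,5,6,7-octahydronaphthalen-4-yl]ethan-1-one F7. The acetyl group is equatorial, so C4 should not epimerize. MeMgBr with CeCl3 (THF, −78 °C) then gives 20.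

Step 15.
- What may go wrong: ipso substitution of the doubly activated methoxy groups by the thiolate, stalling after two demethylations once the ring is a bis-phenoxide, or base-induced reactions of the aldehydes at 110 °C.
- Fallback: a change from external nucleophilic attack to chelation-directed Lewis-acid dealkylation, setting out from 23 and giving 24 directly with no new compound (F0). MgI2·OEt2 (toluene–Et2O, 60–80 °C) binds between each formyl oxygen and its ortho methoxy group and iodide removes the methyl group. No free thiolate is present, so ipso substitution is excluded, and the tertiary alcohol is held as a magnesium alkoxide.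

## Further compounds

F1 | step 6 | N,N-dimethyl-2-(2,4,6-trimethoxyphenyl)acetamide | COc1cc(OC)c(CC(=O)N(C)C)c(OC)c1
F2 | step 6 | 1,1-dimethoxy-N,N-dimethyl-2-(2,4,6-trimethoxyphenyl)ethan-1-amine | COc1cc(OC)c(CC(OC)(OC)N(C)C)c(OC)c1
F3 | step 6 | (2S)-2-[(1R,4S,4aR,7S)-1,7-dimethyl-4-(prop-1-en-2-yl)-1,2,3,4,4a,5,6,7-octahydronaphthalen-7-yl]-N,N-dimethyl-2-(2,4,6-trimethoxyphenyl)acetamide | CN(C)C(=O)[C@H](c1c(OC)cc(OC)cc1OC)[C@]1(C)C=C2[C@H](C)CC[C@H](C(C)=C)[C@H]2CC1
F4 | step 1 | (2S,5S)-2-methyl-5-(prop-1-en-2-yl)cyclohexan-1-one | C[C@H]1CC[C@@H](CC1=O)C(C)=C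
F5 | step 2 | trimethyl{[(3S,6R)-6-methyl-3-(prop-1-en-2-yl)cyclohex-1-en-1-yl]oxy}silane | C[C@@H]1CC[C@H](C(C)=C)C=C1O[Si](C)(C)C
F6 | step 2 | (2R,5S,6R)-2-methyl-6-(3-oxobutyl)-5-(prop-1-en-2-yl)cyclohexan-1-one | C[C@@H]1CC[C@H](C(C)=C)[C@@H](CCC(C)=O)C1=O
F7 | step 12 | 1-[(1R,4S,4aR,7S)-1,7-dimethyl-7-[(1S)-3-methyl-1-(2,4,6-trimethoxyphenyl)butyl]-1,2,3,4,4a,5,6,7-octahydronaphthalen-4-yl]ethan-1-one | CC(C)C[C@H](c1c(OC)cc(OC)cc1OC)[C@]1(C)C=C2[C@H](C)CC[C@H](C(C)=O)[C@H]2CC1
F0 | step 15 | none | none
A1 | alternative 1 | 3-methyl-1-(2,4,6-trimethoxyphenyl)butan-1-ol | CC(C)CC(O)c1c(OC)cc(OC)cc1OC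
A2 | alternative 1 | (1R,4S,4aR)-1,7-dimethyl-4-(prop-1-en-2-yl)-6-(trimethylsilyloxy)-1,2,3,4,4a,5-hexahydronaphthalene | C[C@@H]1CC[C@H](C(C)=C)[C@H]2CC(O[Si](C)(C)C)=C(C)C=C12
A3 | alternative 1 | 6-oxo derivative of compound 19 (C6 ketone next to the quaternary C7) | CC(C)C[C@H](c1c(OC)cc(OC)cc1OC)[C@]1(C)C=C2[C@H](C)CC[C@H](C(C)=C)[C@H]2CC1=O
A4 | alternative 2 | (3E,5E)-2-methylhepta-3,5-dien-2-ol | C/C=C/C=C/C(C)(C)O
A5 | alternative 2 | 6-methyl-6-[(1R)-3-methyl-1-(2,4,6-trimethoxyphenyl)butyl]cyclohex-2-en-1-one, C6 configured as C7 of the target | CC(C)C[C@H](c1c(OC)cc(OC)cc1OC)[C@@]1(C)CCC=CC1=O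
A6 | alternative 2 | endo Diels–Alder adduct of A4 and A5 (cis-fused 8-oxo-octalin with H-4 and H-4a cis) | CC(C)C[C@H](c1c(OC)cc(OC)cc1OC)[C@@]1(C)CC[C@H]2[C@@H](C(C)(C)O)C=C[C@@H](C)[C@H]2C1=O
A7 | alternative 3 | (1R,4S,4aR,7S)-1,7-dimethyl-4-(prop-1-en-2-yl)-1,2,3,4,4a,5,6,7-octahydronaphthalene-7-carbaldehyde | O=C[C@]1(C)C=C2[C@H](C)CC[C@H](C(C)=C)[C@H]2CC1
A8 | alternative 3 | [(1R,4S,4aR,7S)-1,7-dimethyl-4-(prop-1-en-2-yl)-1,2,3,4,4a,5,6,7-octahydronaphthalen-7-yl](2,4,6-trimethoxyphenyl)methanol (both carbinol epimers) | OC(c1c(OC)cc(OC)cc1OC)[C@]1(C)C=C2[C@H](C)CC[C@H](C(C)=C)[C@H]2CC1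
A9 | alternative 3 | (1R,4S,4aR,7S)-1,7-dimethyl-7-[3-methyl-1-(2,4,6-trimethoxyphenyl)but-3-en-1-yl]-4-(prop-1-en-2-yl)-1,2,3,4,4a,5,6,7-octahydronaphthalene (benzylic center uncontrolled) | CC(=C)CC(c1c(OC)cc(OC)cc1OC)[C@]1(C)C=C2[C@H](C)CC[C@H](C(C)=C)[C@H]2CC1
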